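**Remark on the chemistry.** Atoms are numbered along the acid chain (C1 = carboxyl carbon; the peroxide oxygen on C3 is O2, that on C5 is O1, so chain and ring locants coincide). The annulation is planned as unselective at C3, so numbers 20 to 28 denote the single isomer obtained after separation at 20. The CIP label of C3 is R while C1 is an alcohol or ester and S once C1 is an aldehyde or acid; the centre itself is not touched.

## Structural features

The target 28 is a 1,2-dioxolane (O1–O2–C3–C4–C5). C3 carries a methyl group and the acetic acid arm (C2–C1); C5 carries a methyl group and a C6–C17 chain ending in an (E,E)-4-phenylbuta-1,3-dienyl unit (C14–C17 plus phenyl). There are three stereocentres: the fully substituted peroxide carbons C3 (S) and C5 (R), 1,3-related through C4 with arm and chain on opposite faces, and the methyl-bearing C7 (R), 1,3-related to C5 through C6; no two are directly bonded. The fragile elements are the O–O bond (hydrides, hydrogenation, phosphines, low-valent metals, radicals), the conjugated phenyldiene (electrophiles, strong oxidants, Lewis acids) and the β-peroxy carbonyl relationship C1–C2–C3–O2, which can open by β-elimination under base. The real difficulty is the ring: two quaternary C–O centres joined through a peroxide, with the right relative configuration across C4 and the right sense relative to C7, after which every operation must be non-reducing. Neither C3 nor C5 carries hydrogen, so the finished ring cannot epimerise or fragment by the Kornblum–DeLaMare pathway, which makes early ring construction acceptable. The key step uses the fact that C4, C5, the C5 methyl and C6 onward form the skeleton of a 2-methylalk-1-ene (C4 the CH2 terminus, C5 the site of a tertiary cation), while C3 with its methyl and the C2–C1 arm is at the oxidation level of a methyl ketone and can be made electrophilic as a peroxycarbenium ion; joining C3–C4 and then C5–O1 builds the whole ring.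

## Logic of the disconnections

28 ⇒ 25 (through 27 and 26). No skeletal bond is cut; C1 is taken back from acid to aldehyde to alcohol to acetate. The β-peroxy acid is the most base-sensitive function and is best made last under buffered oxidation. The gain is a robust, non-acidic C1. The forward steps must cleave the ester mildly and oxidise without touching the O–O bond or the diene.

25 ⇒ 22 + 23. The C14=C15 double bond is cut. This removes the diene, the only unit that cannot meet a Lewis acid, and puts C15–C17 and the phenyl ring into a purchasable reagent. What remains is a saturated chain ending in a C14 aldehyde. The forward olefination must be E-selective and must spare the acetate and the peroxide.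

22 ⇒ 20 (through 21). No skeletal bond is cut; the C14 aldehyde is traced back to a silyl-protected alcohol, because an aldehyde would not survive the annulation. The forward step needs a silyl cleavage that leaves the acetate in place.

20 ⇒ 5 + 17. The C3–C4 and C5–O1 bonds are cut. This is the only cut that removes the ring and both quaternary stereocentres at once and leaves two pieces free of ring stereochemistry: a four-carbon ketal and the chain alkene. The forward step must bond at the CH2 terminus, close faster than the cation loses a proton, and favour the trans arrangement; the isomers must be separable.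

5 ⇒ 4 ⇒ 2 ⇒ 1. The C3–OMe and C3–OO bonds are traced back to the C=CH2 bond of 2, and the acetate to the free alcohol of 1. Ozonolysis in methanol delivers the ketone-level carbon already bearing the peroxide. The forward step relies on fragmentation of the primary ozonide toward the ketone oxide.

17 ⇒ 16. The C4=C5 double bond is cut to a methyl ketone, which is a stable carrier of C5 through chain building and hydrogenation. The forward step is methylenation of an enolisable ketone.

16 ⇒ 15 ⇒ 13 + 8. The C10–C11 bond is cut (as C10=C11). This joins the chiral C5–C10 piece to a C11–C14 piece that brings the protected oxygen. The forward steps need an aldehyde-selective Wittig reaction beside a methyl ketone and a hydrogenation that spares ketone and silyl ether.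

13 ⇒ 11 ⇒ 10 ⇒ 9. The C10 aldehyde is traced back to an isopropylidene alkene, and the bond between C5 and its methyl is cut. This reaches the chiral-pool aldehyde 9, which holds C7 in the right configuration together with C5, C6 and C8–C10. C7 is β to every carbonyl on the way and cannot epimerise.

8 ⇒ 7 ⇒ 6. The C11–P and O–Si bonds are cut, leading to a purchasable bromo alcohol.

## Other disconnections considered

Alternative 1: The cut removes both C–O bonds of the ring (C3–O2 and C5–O1) and replaces them by the C3–C5 bond of a vinylcyclopropane A2 (1-ethenyl-1,2-dimethylcyclopropane carrying the C6–C14 chain); the two oxygens come from O2.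
- Forward step: a phenylselenyl radical from PhSeSePh and light adds to the vinyl terminus, the cyclopropylcarbinyl radical opens to the tertiary C5 radical, O2 is captured, the peroxyl radical closes 5-exo onto C3 and the selenyl radical is expelled, giving the 3-vinyl dioxolane A1.
- In its favour: the peroxide comes from air under neutral conditions, no hydroperoxide is isolated, silyl ethers are untouched, and A2 need not be stereodefined because both ring carbons become planar during the step.
- Against it here: the vinyl group is not yet the arm. An anti-Markovnikov hydration beside the O–O bond (hydroboration is itself a hazard for a peroxide) and an acetylation are needed merely to reach 20. A2 must be built from 17 by a carbene addition and adjustment of the new substituent, at least three steps. The phenyldiene would not survive selenyl radicals and must again come later. Neither C3 nor C5 is controlled in the absolute sense.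
- Comparison: on stereocontrol the two plans are equals (four isomers from either). On the source of the O–O bond and on mildness Alternative 1 is the better. On structure it delivers the wrong C3 substituent, and on step economy the chosen plan is ahead by about five steps in the longest sequence.

Alternative 2: The cut is the mirror image of the chosen one, C4–C5 and C3–O2, so that C5 becomes the peroxycarbenium carbon and C1–C4 the nucleophile.
- Forward step: the chain ketal A4 (from 17 by ozonolysis in methanol and silylation) is ionised by SnCl4 at low temperature, methyl 3-methylbut-3-enoate A5 bonds through its CH2 terminus (C4) to C5, and the tertiary C3 cation is captured by the silylperoxy oxygen to give the ester A3.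
- In its favour: A3 already has C1 at the acid oxidation level, so only four steps remain (desilylation, oxidation, olefination, saponification) and the three steps to 5 disappear, A5 being purchasable. The first stereocentre (C5) is formed β to C7, closer to the resident centre than in the chosen plan.
- Against it: A5 is an inductively deactivated alkene and the C3 cation sits β to an ester, so proton loss to an unsaturated ester competes with closure. The long fragment, not the small one, must be made into a peroxide and used as the limiting electrophile. The route ends with a basic saponification next to a β-peroxy ester and a diene.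
- Comparison: mechanism and ring-closing mode are the same class and the cis/trans question is identical. Alternative 2 is the better on total step count (about three fewer, equal longest sequence) and possibly on C5/C7 induction. The chosen plan is the better on nucleophile reactivity, on using the cheap partner in excess and on avoiding base at the end.

Alternative 3: Only C5–O1 is cut; C3–O2 is already present in an open-chain tertiary triethylsilyl peroxide A7 that carries a methylidene group on C5, with the C3 configuration derived from a Sharpless asymmetric epoxidation.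
- Forward step: a cobalt hydride, formed from the divalent cobalt complex Co(salen), N-fluoro-2,4,6-trimethylpyridinium tetrafluoroborate and PhSiH3, transfers a hydrogen atom to the methylidene carbon (which becomes the C5 methyl). The tertiary C5 radical is oxidised through a higher-valent alkylcobalt species to a cation equivalent, and the silylperoxy oxygen on C3 captures it with loss of the silyl group as its fluoride, giving the dioxolane A6.
- In its favour: C3 is fixed in the absolute sense before ring closure, so only C5 is open and two isomers must be separated instead of four, with the C3/C7 relationship secure. Conditions are neutral and compatible with silyl ethers.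
- Against it: A7 needs a long linear sequence (joining the chain to the C1–C4 unit with the skipped alkene in place, epoxidation, stereospecific conversion of the epoxy alcohol into the tertiary peroxide, two silylations). A silane and a metal hydride operate beside an O–O bond. The C5 selectivity again rests on 1,3-induction from C3. In A6 the arm ether is more labile than the chain ether, which forces the acid to be made before the diene and costs protecting-group steps.
- Comparison: Alternative 3 is the better on stereocontrol and at least equal on mildness. Mechanistically it replaces a polar two-bond annulation by a radical–polar one-bond closure. On convergence and step economy the chosen plan is clearly ahead, since it reaches the ring in seven linear steps from 9.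

Key step: step 12

## Route

Step 1
Reactants: 1 3-methylbut-3-en-1-ol
Product: 2 3-methylbut-3-en-1-yl acetate
Conditions: Ac2O, pyridine, DMAP (cat.), CH2Cl2, 0 °C to rt
Reagents that add atoms: acetic anhydride, CC(=O)OC(C)=O
Why: Standard DMAP-catalysed O-acylation of a primary alcohol; the acetate is inert to ozone, tolerated by SnCl4 at low temperature and keeps C1 at the alcohol level until the end.

Step 2
Reactants: 2 3-methylbut-3-en-1-yl acetate
Product: 4 3-hydroperoxy-3-methoxybutyl acetate, via carbonyl oxide 3 (not isolated)
Conditions: O3, CH2Cl2/MeOH, −78 °C; N2 purge; no reductive work-up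
Reagents that add atoms: ozone, [O-][O+]=O; methanol, CO
Why: Ozonolysis in a participating solvent (Criegee mechanism): the primary ozonide of the 1,1-disubstituted alkene fragments to formaldehyde and the more substituted carbonyl oxide 3, which methanol traps as the α-methoxy hydroperoxide. The small peroxide is kept cold and in solution, never distilled, and handled behind a shield.

Step 3
Reactants: 4 3-hydroperoxy-3-methoxybutyl acetate
Product: 5 3-methoxy-3-(triethylsilylperoxy)butyl acetate (racemic)
Conditions: Et3SiCl, imidazole, DMF, 0 °C
Reagents that add atoms: chlorotriethylsilane, CC[Si](Cl)(CC)CC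
Why: Routine O-silylation of a hydroperoxide; the tertiary peroxide has no α-hydrogen for base-induced fragmentation, and the silyl peroxyketal is the form that a Lewis acid ionises cleanly at the methoxy group.

Step 4
Reactants: 6 4-bromobutan-1-ol
Product: 7 (4-bromobutoxy)triisopropylsilane
Conditions: i-Pr3SiCl, imidazole, CH2Cl2, 0 °C to rt
Reagents that add atoms: chlorotriisopropylsilane, CC(C)[Si](Cl)(C(C)C)C(C)C
Why: Standard silylation; it stops the bromo alcohol from cyclising to tetrahydrofuran and installs the C14 ether that later withstands ylides, hydrogenation and SnCl4.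

Step 5
Reactants: 7 (4-bromobutoxy)triisopropylsilane
Product: 8 triphenyl[4-(triisopropylsilyloxy)butyl]phosphonium bromide
Conditions: PPh3, MeCN, reflux
Reagents that add atoms: triphenylphosphine, c1ccc(cc1)P(c1ccccc1)c1ccccc1
Why: SN2 quaternisation of triphenylphosphine by a primary bromide under neutral conditions that leave the silyl ether intact.

Step 6
Reactants: 9 (R)-citronellal
Product: 10 (4R)-4,8-dimethylnon-7-en-2-ol (both C2 epimers)
Conditions: MeMgBr, Et2O, 0 °C; aq NH4Cl
Reagents that add atoms: methylmagnesium bromide, C[Mg]Br
Why: Grignard addition to the aldehyde brings in the carbon that becomes the C5 methyl; the carbinol centre forms unselectively but is oxidised in step 7, and C7 is β to the carbonyl and cannot epimerise.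

Step 7
Reactants: 10 (4R)-4,8-dimethylnon-7-en-2-ol
Product: 11 (4R)-4,8-dimethylnon-7-en-2-one
Conditions: Dess–Martin periodinane, CH2Cl2, 0 °C to rt
Reagents that add atoms: none
Why: Dess–Martin oxidation of a secondary alcohol to the methyl ketone under near-neutral conditions that leave the trisubstituted alkene untouched.

Step 8
Reactants: 11 (4R)-4,8-dimethylnon-7-en-2-one
Product: 13 (4R)-4-methyl-6-oxoheptanal, via ozonide 12 (not isolated)
Conditions: O3, CH2Cl2, −78 °C; PPh3, −78 °C to rt
Reagents that add atoms: ozone, [O-][O+]=O
Why: Ozonolysis cleaves the only alkene and PPh3 reduces the ozonide to the C10 aldehyde with loss of acetone; the ketone is inert, and the 1,6-keto aldehyde is used at once to avoid aldol cyclisation.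

Step 9
Reactants: 8 triphenyl[4-(triisopropylsilyloxy)butyl]phosphonium bromide; 13 (4R)-4-methyl-6-oxoheptanal
Product: 15 (4R,7Z)-4-methyl-11-(triisopropylsilyloxy)undec-7-en-2-one, via phosphorus ylide 14 (not isolated)
Conditions: NaN(SiMe3)2, THF, 0 °C; then 13, −78 °C to 0 °C
Reagents that add atoms: none
Why: Wittig olefination with an unstabilised ylide, which adds to the aldehyde much faster than to the methyl ketone at −78 °C and forms C10=C11; the alkene geometry (mainly Z) is irrelevant because step 10 removes it.

Step 10
Reactants: 15 (4R,7Z)-4-methyl-11-(triisopropylsilyloxy)undec-7-en-2-one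
Product: 16 (4R)-4-methyl-11-(triisopropylsilyloxy)undecan-2-one
Conditions: H2 (1 atm), Pd/C, EtOAc, rt
Reagents that add atoms: none
Why: Heterogeneous hydrogenation of a disubstituted alkene; the ketone and the silyl ether are not reduced under these conditions, and the hydrogenation is done before any peroxide is present.

Step 11
Reactants: 16 (4R)-4-methyl-11-(triisopropylsilyloxy)undecan-2-one
Product: 17 {[(8R)-8,10-dimethylundec-10-en-1-yl]oxy}triisopropylsilane
Conditions: Ph3PCH3Br, KOt-Bu, THF, 0 °C to rt
Reagents that add atoms: methyltriphenylphosphonium bromide, C[P+](c1ccccc1)(c1ccccc1)c1ccccc1.[Br-]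
Why: Wittig methylenation of the methyl ketone gives the 1,1-disubstituted alkene whose CH2 carbon is C4; C7 is β to the carbonyl, so enolisation cannot touch it.

Step 12
Reactants: 5 3-methoxy-3-(triethylsilylperoxy)butyl acetate; 17 {[(8R)-8,10-dimethylundec-10-en-1-yl]oxy}triisopropylsilane
Product: 20 2-[(3R,5R)-3,5-dimethyl-5-[(2R)-2-methyl-9-(triisopropylsilyloxy)nonyl]-1,2-dioxolan-3-yl]ethyl acetate, via peroxycarbenium ion 18 (not isolated), via tertiary carbocation 19 (not isolated)
Conditions: 5 (1.5 equiv), SnCl4 (1.5 equiv), CH2Cl2, −78 °C; aq NaHCO3 at −78 °C; silica gel, then preparative HPLC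
Reagents that add atoms: none
Why: SnCl4 removes methoxide from 5 and gives the planar C3 peroxycarbenium ion 18, which the acetate carbonyl can at most stabilise reversibly through a six-membered bridge. The CH2 terminus of 17 (C4) bonds to C3 in the Markovnikov sense and leaves the tertiary C5 cation 19. The silyl-bearing peroxide oxygen, 1,5-related to C5, collapses onto the cation and gives up the triethylsilyl group (formally as Et3SiOMe), so the dioxolane closes as a five-membered capture of a carbocation by oxygen, to which no exo or endo label applies because no bond at C5 is broken. The closest known reaction type is the Lewis acid promoted (3+2) annulation of triethylsilyl peroxyketals with 1,1-disubstituted alkenes. C3 is created in the C–C bond formation on an achiral cation with C7 too far from the bonding carbon C4 to bias the face, so both C3 configurations should form in similar amounts. C5 is created in the closure under control of C3: the envelope that keeps the acetoxyethyl arm and the long chain on opposite faces, each larger than its geminal methyl, should be favoured, which is the trans relationship required, though only moderately. The step needs reaction at the 1,1-disubstituted alkene only (it is the sole π-nucleophile and the triisopropylsilyl ether is inert at −78 °C), bonding at the CH2 terminus (secured by the tertiary cation) and closure faster than proton loss or chloride capture (secured by the intramolecular oxygen). The cheap ketal is used in excess, and 20 is separated from its three C3/C5 isomers, the ring configuration to be assigned by NOE and the relationship to C7 by correlation.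

Step 13
Reactants: 20 2-[(3R,5R)-3,5-dimethyl-5-[(2R)-2-methyl-9-(triisopropylsilyloxy)nonyl]-1,2-dioxolan-3-yl]ethyl acetate
Product: 21 2-[(3R,5R)-5-[(2R)-9-hydroxy-2-methylnonyl]-3,5-dimethyl-1,2-dioxolan-3-yl]ethyl acetate
Conditions: HF·pyridine, pyridine, THF, 0 °C to rt
Reagents that add atoms: none
Why: Fluoride cleavage of the primary triisopropylsilyl ether with buffered HF·pyridine; without basic fluoride the acetate neither cleaves nor migrates, and the di-tertiary peroxide is inert.

Step 14
Reactants: 21 2-[(3R,5R)-5-[(2R)-9-hydroxy-2-methylnonyl]-3,5-dimethyl-1,2-dioxolan-3-yl]ethyl acetate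
Product: 22 2-[(3R,5R)-3,5-dimethyl-5-[(2R)-2-methyl-9-oxononyl]-1,2-dioxolan-3-yl]ethyl acetate
Conditions: Dess–Martin periodinane, pyridine, CH2Cl2, 0 °C to rt
Reagents that add atoms: none
Why: Dess–Martin oxidation of the primary alcohol to the C14 aldehyde; a hypervalent iodine oxidant is non-reducing and non-basic, so peroxide and acetate are unaffected.

Step 15
Reactants: 22 2-[(3R,5R)-3,5-dimethyl-5-[(2R)-2-methyl-9-oxononyl]-1,2-dioxolan-3-yl]ethyl acetate; 23 diethyl [(2E)-3-phenylprop-2-en-1-yl]phosphonate
Product: 25 2-[(3R,5R)-3,5-dimethyl-5-[(2R,9E,11E)-2-methyl-12-phenyldodeca-9,11-dien-1-yl]-1,2-dioxolan-3-yl]ethyl acetate, via lithiated phosphonate 24 (not isolated)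
Conditions: 23 (1.3 equiv), n-BuLi (1.25 equiv), THF, −78 °C; then 22, −78 °C to rt
Reagents that add atoms: none
Why: Horner–Wadsworth–Emmons olefination with an allylic phosphonate anion forms C14=C15 mainly E, and the cinnamyl double bond keeps its E geometry. The anion is pre-formed with a deficit of butyllithium so that no alkyllithium meets the peroxide, and at −78 °C it adds to the aldehyde faster than to the acetate.

Step 16
Reactants: 25 2-[(3R,5R)-3,5-dimethyl-5-[(2R,9E,11E)-2-methyl-12-phenyldodeca-9,11-dien-1-yl]-1,2-dioxolan-3-yl]ethyl acetate
Product: 26 2-[(3R,5R)-3,5-dimethyl-5-[(2R,9E,11E)-2-methyl-12-phenyldodeca-9,11-dien-1-yl]-1,2-dioxolan-3-yl]ethan-1-ol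
Conditions: K2CO3 (0.3 equiv), MeOH, 0 °C to rt
Reagents that add atoms: none
Why: Carbonate-catalysed transesterification of the acetate with methanol; both peroxide carbons are quaternary, so Kornblum–DeLaMare fragmentation is impossible, and the diene is inert to mild base.

Step 17
Reactants: 26 2-[(3R,5R)-3,5-dimethyl-5-[(2R,9E,11E)-2-methyl-12-phenyldodeca-9,11-dien-1-yl]-1,2-dioxolan-3-yl]ethan-1-ol
Product: 27 2-[(3S,5R)-3,5-dimethyl-5-[(2R,9E,11E)-2-methyl-12-phenyldodeca-9,11-dien-1-yl]-1,2-dioxolan-3-yl]acetaldehyde
Conditions: Dess–Martin periodinane, pyridine, CH2Cl2, 0 °C; used at once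
Reagents that add atoms: none
Why: Buffered, cold Dess–Martin oxidation gives the β-peroxy aldehyde without the basic conditions that could open the ring by β-elimination and without touching the diene; the C3 label becomes S only because the arm gains CIP priority.

Step 18
Reactants: 27 2-[(3S,5R)-3,5-dimethyl-5-[(2R,9E,11E)-2-methyl-12-phenyldodeca-9,11-dien-1-yl]-1,2-dioxolan-3-yl]acetaldehyde
Product: 28 2-[(3S,5R)-3,5-dimethyl-5-[(2R,9E,11E)-2-methyl-12-phenyldodeca-9,11-dien-1-yl]-1,2-dioxolan-3-yl]acetic acid
Conditions: NaClO2, NaH2PO4, 2-methylbut-2-ene (excess), t-BuOH/H2O, 0 °C to rt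
Reagents that add atoms: sodium chlorite, [Na+].[O-]Cl=O
Why: Pinnick oxidation converts the aldehyde into the acid at about pH 4; excess 2-methylbut-2-ene removes hypochlorous acid before it can add to the phenyldiene, and chlorite does not attack the peroxide.

## Compound list

1 | 3-methylbut-3-en-1-ol | C=C(C)CCO | starting material
2 | 3-methylbut-3-en-1-yl acetate | C=C(C)CCOC(C)=O | intermediate
3 | 4-acetoxybutan-2-one O-oxide (carbonyl oxide) | CC(=[O+][O-])CCOC(C)=O | intermediate
4 | 3-hydroperoxy-3-methoxybutyl acetate (racemic) | CC(OC)(CCOC(C)=O)OO | intermediate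
5 | 3-methoxy-3-(triethylsilylperoxy)butyl acetate (racemic) | CC(OC)(CCOC(C)=O)OO[Si](CC)(CC)CC | intermediate
6 | 4-bromobutan-1-ol | OCCCCBr | starting material
7 | (4-bromobutoxy)triisopropylsilane | BrCCCCO[Si](C(C)C)(C(C)C)C(C)C | intermediate
8 | triphenyl[4-(triisopropylsilyloxy)butyl]phosphonium bromide | CC(C)[Si](OCCCC[P+](c1ccccc1)(c1ccccc1)c1ccccc1)(C(C)C)C(C)C.[Br-] | intermediate
9 | (R)-citronellal, (3R)-3,7-dimethyloct-6-enal | C[C@H](CCC=C(C)C)CC=O | starting material
10 | (4R)-4,8-dimethylnon-7-en-2-ol (both C2 epimers) | C[C@H](CCC=C(C)C)CC(C)O | intermediate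
11 | (4R)-4,8-dimethylnon-7-en-2-one | C[C@H](CCC=C(C)C)CC(C)=O | intermediate
12 | 3,3-dimethyl-5-[(3R)-3-methyl-5-oxohexyl]-1,2,4-trioxolane (both epimers at the ring carbon) | C[C@H](CCC1OOC(C)(C)O1)CC(C)=O | intermediate
13 | (4R)-4-methyl-6-oxoheptanal | C[C@H](CCC=O)CC(C)=O | intermediate
14 | triphenyl[4-(triisopropylsilyloxy)butylidene]phosphorane | CC(C)[Si](OCCCC=P(c1ccccc1)(c1ccccc1)c1ccccc1)(C(C)C)C(C)C | intermediate
15 | (4R,7Z)-4-methyl-11-(triisopropylsilyloxy)undec-7-en-2-one | C[C@H](CC/C=C\CCCO[Si](C(C)C)(C(C)C)C(C)C)CC(C)=O | intermediate
16 | (4R)-4-methyl-11-(triisopropylsilyloxy)undecan-2-one | C[C@H](CCCCCCCO[Si](C(C)C)(C(C)C)C(C)C)CC(C)=O | intermediate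
17 | {[(8R)-8,10-dimethylundec-10-en-1-yl]oxy}triisopropylsilane | C[C@H](CCCCCCCO[Si](C(C)C)(C(C)C)C(C)C)CC(C)=C | intermediate
18 | (4-acetoxybutan-2-ylidene)(triethylsilyloxy)oxonium, the C3 peroxycarbenium ion | CC(=[O+]O[Si](CC)(CC)CC)CCOC(C)=O | intermediate
19 | tertiary C5 carbocation formed from 18 and 17 (C7 R, both C3 configurations) | C[C@H](CCCCCCCO[Si](C(C)C)(C(C)C)C(C)C)C[C+](C)CC(C)(CCOC(C)=O)OO[Si](CC)(CC)CC | intermediate
20 | 2-[(3R,5R)-3,5-dimethyl-5-[(2R)-2-methyl-9-(triisopropylsilyloxy)nonyl]-1,2-dioxolan-3-yl]ethyl acetate | C[C@H](CCCCCCCO[Si](C(C)C)(C(C)C)C(C)C)C[C@]1(C)C[C@@](C)(CCOC(C)=O)OO1 | intermediate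
21 | 2-[(3R,5R)-5-[(2R)-9-hydroxy-2-methylnonyl]-3,5-dimethyl-1,2-dioxolan-3-yl]ethyl acetate | C[C@H](CCCCCCCO)C[C@]1(C)C[C@@](C)(CCOC(C)=O)OO1 | intermediate
22 | 2-[(3R,5R)-3,5-dimethyl-5-[(2R)-2-methyl-9-oxononyl]-1,2-dioxolan-3-yl]ethyl acetate | C[C@H](CCCCCCC=O)C[C@]1(C)C[C@@](C)(CCOC(C)=O)OO1 | intermediate
23 | diethyl [(2E)-3-phenylprop-2-en-1-yl]phosphonate (diethyl cinnamylphosphonate) | CCOP(=O)(OCC)C/C=C/c1ccccc1 | starting material
24 | lithium salt of the α-carbanion of 23 | CCOP(=O)(OCC)[CH-]/C=C/c1ccccc1.[Li+] | intermediate
25 | 2-[(3R,5R)-3,5-dimethyl-5-[(2R,9E,11E)-2-methyl-12-phenyldodeca-9,11-dien-1-yl]-1,2-dioxolan-3-yl]ethyl acetate | C[C@H](CCCCCC/C=C/C=C/c1ccccc1)C[C@]1(C)C[C@@](C)(CCOC(C)=O)OO1 | intermediate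
26 | 2-[(3R,5R)-3,5-dimethyl-5-[(2R,9E,11E)-2-methyl-12-phenyldodeca-9,11-dien-1-yl]-1,2-dioxolan-3-yl]ethan-1-ol | C[C@H](CCCCCC/C=C/C=C/c1ccccc1)C[C@]1(C)C[C@@](C)(CCO)OO1 | intermediate
27 | 2-[(3S,5R)-3,5-dimethyl-5-[(2R,9E,11E)-2-methyl-12-phenyldodeca-9,11-dien-1-yl]-1,2-dioxolan-3-yl]acetaldehyde | C[C@H](CCCCCC/C=C/C=C/c1ccccc1)C[C@]1(C)C[C@@](C)(CC=O)OO1 | intermediate
28 | 2-[(3S,5R)-3,5-dimethyl-5-[(2R,9E,11E)-2-methyl-12-phenyldodeca-9,11-dien-1-yl]-1,2-dioxolan-3-yl]acetic acid | C[C@H](CCCCCC/C=C/C=C/c1ccccc1)C[C@]1(C)C[C@@](C)(CC(=O)O)OO1 | target

## Step count and least certain steps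

Total: 18 steps. Longest linear sequence: 13 steps (steps 6 to 18, from 9).

**Step 12 (key step).**
- Most likely failure: poor facial discrimination in both bond-forming events, so that 20 is a minor part of a four-isomer mixture. Losses may add to this: the acetate-bearing cation 18 can be diverted by carbonyl participation or by deprotonation to a vinyl peroxide, and 19 can lose a proton before it closes. The two trans isomers differ only in the C5/C7 relationship and may resist separation.
- Fallback (roles of the partners exchanged): setting out from 17, ozonolysis in CH2Cl2/MeOH at −78 °C would give the hydroperoxy ketal F1, and silylation (Et3SiCl, imidazole) the triethylsilyl peroxyketal F2 (the same compound as A4). SnCl4 at −78 °C with an excess of 2 would then form C4–C5 first and close C3–O2, coming back to the route at 20. The electrophile then has no participating group, and its cationic carbon is β to C7, so the first stereocentre is set next to the resident one.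
- If the trans pair stays inseparable at 20, the separation is deferred to 25, which carries a chromophore.

**Step 15.**
- Most likely failure: acyl transfer from the acetate to the phosphonate carbanion, attack of the carbanion on the O–O bond, and incomplete E selectivity at C14=C15.
- Fallback (order of the end game changed, so that no ester is present during the olefination and the diene never meets an oxidant): setting out from 20, K2CO3 in MeOH would give the alcohol F3, Dess–Martin oxidation the aldehyde F4, and Pinnick oxidation the acid F5. HF·pyridine would then free C14 in the hydroxy acid F6, and Dess–Martin oxidation would give the oxo acid F7. Olefination with 24 (2.2 equiv, the first equivalent forming the lithium carboxylate) comes back to the route at 28 in the same number of steps.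

**Step 17 (with step 18).**
- Most likely failure: enolisation of the β-peroxy aldehyde followed by β-elimination of the peroxide oxygen, which opens the ring during oxidation, work-up or storage. In step 18, incomplete scavenging would let hypochlorous acid add to the diene.
- Fallback: setting out from 26, a single oxoammonium oxidation (TEMPO cat., PhI(OAc)2, MeCN/aqueous pH 7 buffer), in which the aldehyde is hydrated and oxidised as it forms, would arrive directly at 28 with no isolated aldehyde and no chlorine oxidant (no new compound: F0).

**Step 9.**
- Most likely failure: deprotonation of the keto aldehyde by the basic ylide (enolate formation, aldol cyclisation of the 1,6-dicarbonyl) and partial olefination of the ketone.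
- Fallback (ketone carried as the alcohol): setting out from 10, ozonolysis (O3; PPh3) would give the hydroxy aldehyde F8, Wittig reaction with 14 (2.2 equiv) the alkenol F9, and hydrogenation (H2, Pd/C) the saturated alcohol F10. Dess–Martin oxidation comes back to the route at 16.

## Further compounds

F1 | step 12 | {[(8R)-10-hydroperoxy-10-methoxy-8-methylundecyl]oxy}triisopropylsilane (both C10 epimers) | C[C@H](CCCCCCCO[Si](C(C)C)(C(C)C)C(C)C)CC(C)(OC)OO
F2 | step 12 | triethyl{[(4R)-2-methoxy-4-methyl-11-(triisopropylsilyloxy)undecan-2-yl]peroxy}silane (both C2 epimers) | C[C@H](CCCCCCCO[Si](C(C)C)(C(C)C)C(C)C)CC(C)(OC)OO[Si](CC)(CC)CC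
F3 | step 15 | 2-[(3R,5R)-3,5-dimethyl-5-[(2R)-2-methyl-9-(triisopropylsilyloxy)nonyl]-1,2-dioxolan-3-yl]ethan-1-ol | C[C@H](CCCCCCCO[Si](C(C)C)(C(C)C)C(C)C)C[C@]1(C)C[C@@](C)(CCO)OO1
F4 | step 15 | 2-[(3S,5R)-3,5-dimethyl-5-[(2R)-2-methyl-9-(triisopropylsilyloxy)nonyl]-1,2-dioxolan-3-yl]acetaldehyde | C[C@H](CCCCCCCO[Si](C(C)C)(C(C)C)C(C)C)C[C@]1(C)C[C@@](C)(CC=O)OO1
F5 | step 15 | 2-[(3S,5R)-3,5-dimethyl-5-[(2R)-2-methyl-9-(triisopropylsilyloxy)nonyl]-1,2-dioxolan-3-yl]acetic acid | C[C@H](CCCCCCCO[Si](C(C)C)(C(C)C)C(C)C)C[C@]1(C)C[C@@](C)(CC(=O)O)OO1
F6 | step 15 | 2-[(3S,5R)-5-[(2R)-9-hydroxy-2-methylnonyl]-3,5-dimethyl-1,2-dioxolan-3-yl]acetic acid | C[C@H](CCCCCCCO)C[C@]1(C)C[C@@](C)(CC(=O)O)OO1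
F7 | step 15 | 2-[(3S,5R)-3,5-dimethyl-5-[(2R)-2-methyl-9-oxononyl]-1,2-dioxolan-3-yl]acetic acid | C[C@H](CCCCCCC=O)C[C@]1(C)C[C@@](C)(CC(=O)O)OO1
F0 | step 17 | none | none
F8 | step 9 | (4R)-6-hydroxy-4-methylheptanal (both C6 epimers) | C[C@H](CCC=O)CC(C)O
F9 | step 9 | (4R,7Z)-4-methyl-11-(triisopropylsilyloxy)undec-7-en-2-ol (both C2 epimers) | C[C@H](CC/C=C\CCCO[Si](C(C)C)(C(C)C)C(C)C)CC(C)O
F10 | step 9 | (4R)-4-methyl-11-(triisopropylsilyloxy)undecan-2-ol (both C2 epimers) | C[C@H](CCCCCCCO[Si](C(C)C)(C(C)C)C(C)C)CC(C)O
A1 | alternative 1 | (3S,5R)-3-ethenyl-3,5-dimethyl-5-[(2R)-2-methyl-9-(triisopropylsilyloxy)nonyl]-1,2-dioxolane | C[C@H](CCCCCCCO[Si](C(C)C)(C(C)C)C(C)C)C[C@]1(C)C[C@@](C)(C=C)OO1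
A2 | alternative 1 | 1-ethenyl-1,2-dimethyl-2-[(2R)-2-methyl-9-(triisopropylsilyloxy)nonyl]cyclopropane (ring configuration immaterial) | C[C@H](CCCCCCCO[Si](C(C)C)(C(C)C)C(C)C)CC1(C)CC1(C)C=C
A3 | alternative 2 | methyl 2-[(3S,5R)-3,5-dimethyl-5-[(2R)-2-methyl-9-(triisopropylsilyloxy)nonyl]-1,2-dioxolan-3-yl]acetate | C[C@H](CCCCCCCO[Si](C(C)C)(C(C)C)C(C)C)C[C@]1(C)C[C@@](C)(CC(=O)OC)OO1
A4 | alternative 2 | triethyl{[(4R)-2-methoxy-4-methyl-11-(triisopropylsilyloxy)undecan-2-yl]peroxy}silane (both C2 epimers) | C[C@H](CCCCCCCO[Si](C(C)C)(C(C)C)C(C)C)CC(C)(OC)OO[Si](CC)(CC)CC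
A5 | alternative 2 | methyl 3-methylbut-3-enoate | C=C(C)CC(=O)OC
A6 | alternative 3 | triethyl{2-[(3R,5R)-3,5-dimethyl-5-[(2R)-2-methyl-9-(triisopropylsilyloxy)nonyl]-1,2-dioxolan-3-yl]ethoxy}silane | C[C@H](CCCCCCCO[Si](C(C)C)(C(C)C)C(C)C)C[C@]1(C)C[C@@](C)(CCO[Si](CC)(CC)CC)OO1
A7 | alternative 3 | (3S,7R)-3,7-dimethyl-5-methylidene-3-(triethylsilylperoxy)-1-(triethylsilyloxy)-14-(triisopropylsilyloxy)tetradecane | C[C@H](CCCCCCCO[Si](C(C)C)(C(C)C)C(C)C)CC(=C)C[C@@](C)(CCO[Si](CC)(CC)CC)OO[Si](CC)(CC)CC
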